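**Plan**
1. Retrosynthetic cuts, in order: the Si–O and pivaloyl C–O bonds; the side-chain C=C at C5 (back to a C5 aldehyde and malonic acid); then C3–C3a and O1–C7a together, which opens the dihydrofuran ring to 4-iodo-3-methoxybenzaldehyde and a cis-aryl oxirane; last the oxirane oxygen and the aryl–alkyne bond of the syringyl arm.
2. Enabling feature: the furan ring is fused to the benzene ring at two neighbouring carbons, C3a (C–C bond) and C7a (C–O bond); C7a has the C7 methoxy carbon as its other neighbour, and O1–C2–C3 is the skeleton of an aryl oxirane. An aryl iodide with iodine at C7a can therefore be alkylated at its single free ortho carbon and etherified at the ipso carbon by that oxirane.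
3. Forward order: syringyl arm (aryl bromide, alkyne, Z-alkene, cis-epoxide); iodo-aldehyde for the benzo ring; the dihydrofuran ring (the only ring formed) by palladium/norbornene annulation; C5 chain extension to the E-acrylic acid; deprotection.
4. Stereochemistry: both stereocentres come from the Jacobsen–Katsuki epoxidation of the Z-alkene, which gives the (2R,3S)-cis-oxirane. In the annulation C2 is retained and C3 inverted, so cis becomes trans-(2S,3R). The E-alkene comes from the decarboxylative Knoevenagel–Doebner condensation.

Key step: step 7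

Assumption: the SMILES is read as the trans-(2S,3R) enantiomer; atom numbers are those of 2,3-dihydro-1-benzofuran (O1, C2, C3, C3a, C4–C7, C7a).

**Route**

Step 1
Reactants: 1 4-bromo-2,6-dimethoxyphenol
Product: 2 4-bromo-2,6-dimethoxyphenyl pivalate (2,2-dimethylpropanoate)
Conditions: PivCl, Et3N, DMAP (cat.), CH2Cl2, 0 °C to rt
Reagents that add atoms: pivaloyl chloride, CC(C)(C)C(Cl)=O
Why: DMAP-catalysed O-acylation of a phenol with an acid chloride; the hindered ester protects the phenol and makes the aryl ring electron-poor for the later oxirane chemistry.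

Step 2
Reactants: 2 4-bromo-2,6-dimethoxyphenyl pivalate; 3 tert-butyldimethyl(prop-2-yn-1-yloxy)silane
Product: 4 4-[3-(tert-butyldimethylsilyloxy)prop-1-yn-1-yl]-2,6-dimethoxyphenyl pivalate
Conditions: PdCl2(PPh3)2 (3 mol %), CuI (5 mol %), Et3N, DMF, 70 °C
Reagents that add atoms: none
Why: Sonogashira coupling of an aryl bromide with a terminal alkyne; the aryl pivalate and the silyl ether are inert to the tertiary amine base.

Step 3
Reactants: 4 4-[3-(tert-butyldimethylsilyloxy)prop-1-yn-1-yl]-2,6-dimethoxyphenyl pivalate
Product: 5 4-[(Z)-3-(tert-butyldimethylsilyloxy)prop-1-en-1-yl]-2,6-dimethoxyphenyl pivalate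
Conditions: H2 (1 atm), Lindlar catalyst (Pd on CaCO3 poisoned with Pb(OAc)2), quinoline, EtOAc, rt
Reagents that add atoms: none
Why: Lindlar semi-hydrogenation delivers both hydrogens to the same face of the alkyne on the lead-poisoned palladium surface, giving the Z-alkene, and quinoline slows further reduction.

Step 4
Reactants: 5 4-[(Z)-3-(tert-butyldimethylsilyloxy)prop-1-en-1-yl]-2,6-dimethoxyphenyl pivalate
Product: 6 4-[(2R,3S)-3-{[(tert-butyldimethylsilyl)oxy]methyl}oxiran-2-yl]-2,6-dimethoxyphenyl pivalate (cis-epoxide)
Conditions: (R,R)-(salen)MnCl [(R,R)-N,N'-bis(3,5-di-tert-butylsalicylidene)-1,2-cyclohexanediaminomanganese chloride] (5 mol %), 4-phenylpyridine N-oxide (20 mol %), aq NaOCl (pH 11.3), CH2Cl2, 0 °C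
Reagents that add atoms: sodium hypochlorite, [Na+].[O-]Cl
Why: Jacobsen–Katsuki epoxidation, for which cis-disubstituted aryl alkenes are the best substrate class; the (R,R) catalyst should transfer oxygen to the face that makes the benzylic carbon R (as with cis-β-methylstyrene and cis-cinnamates), setting both stereocentres of the (2R,3S)-cis-oxirane at once.

Step 5
Reactants: 7 methyl 4-iodo-3-methoxybenzoate
Product: 8 (4-iodo-3-methoxyphenyl)methanol
Conditions: iBu2AlH (2.5 equiv), CH2Cl2, −78 to 0 °C; aq potassium sodium tartrate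
Reagents that add atoms: none
Why: Ester reduction by two hydride transfers from the aluminium hydride gives the benzylic alcohol, and the aryl C–I bond does not react at these temperatures.

Step 6
Reactants: 8 (4-iodo-3-methoxyphenyl)methanol
Product: 9 4-iodo-3-methoxybenzaldehyde
Conditions: MnO2 (activated, 10 equiv), CH2Cl2, rt
Reagents that add atoms: none
Why: Benzylic alcohol oxidation on activated MnO2 stops at the aldehyde and tolerates the aryl iodide.

Step 7
Reactants: 9 4-iodo-3-methoxybenzaldehyde; 6 4-[(2R,3S)-3-{[(tert-butyldimethylsilyl)oxy]methyl}oxiran-2-yl]-2,6-dimethoxyphenyl pivalate (1.5 equiv)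
Product: 10 4-[(2S,3R)-3-{[(tert-butyldimethylsilyl)oxy]methyl}-5-formyl-7-methoxy-2,3-dihydro-1-benzofuran-2-yl]-2,6-dimethoxyphenyl pivalate (trans)
Conditions: Pd(OAc)2 (10 mol %), RuPhos (20 mol %), isopropyl bicyclo[2.2.1]hept-5-ene-2-carboxylate (norbornene co-catalyst, 50 mol %), K2CO3 (2.5 equiv), DMF, 100 °C, argon
Reagents that add atoms: none
Why: Proposed new method: oxidative addition of the C–I bond of 9 to zerovalent palladium, carbopalladation of the norbornene and C–H palladation at C5 of 9 (its only free ortho carbon, the future C3a) should give the aryl-norbornyl palladacycle of divalent palladium, whose metal attacks C3 of oxirane 6 from the face opposite to the C–O bond (SN2-type oxidative addition to tetravalent palladium); aryl–alkyl reductive elimination then makes C3–C3a, β-carbon elimination expels the norbornene, and the C2 alkoxide left on the side chain is arylated at the ipso carbon C7a by C–O reductive elimination, which returns zerovalent palladium. The closest known reaction types are the palladium/norbornene (Catellani-type) annulation of aryl iodides with terminal epoxides, which gives 2-substituted 2,3-dihydrobenzofurans through the same two bond formations, and the invertive ortho alkylation of such palladacycles by secondary alkyl iodides; an internal aryl-substituted oxirane has not been used. The dihydrofuran ring closes in the last event, a C–O reductive elimination from a six-membered aryl(alkoxo)palladium chelate, that is a 5-exo closure of O1 onto C7a. C3 is the only stereocentre made here and is fixed by inversion at the oxirane carbon, whereas C2 keeps its C–O bond and its configuration from step 4, so the (2R,3S)-cis-oxirane should map onto the (2S,3R)-trans ring. The selectivity needed is attack at C3 and not at benzylic C2, without ionisation of the benzylic C–O bond; the electron-poor 4-pivaloyloxy-3,5-dimethoxyphenyl group (no para donor, two inductively withdrawing meta methoxy groups), a CH2OSi substituent at C3 that is less bulky at the reacting carbon than the aryl group at C2, and the soft, bulky metal nucleophile are meant to secure it. On the arene, the C7 methoxy group ortho to iodine prevents a second alkylation and promotes norbornene extrusion, and the para formyl group should speed the C–O reductive elimination.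

Step 8
Reactants: 10 4-[(2S,3R)-3-{[(tert-butyldimethylsilyl)oxy]methyl}-5-formyl-7-methoxy-2,3-dihydro-1-benzofuran-2-yl]-2,6-dimethoxyphenyl pivalate
Product: 12 (E)-3-[(2S,3R)-3-{[(tert-butyldimethylsilyl)oxy]methyl}-2-[3,5-dimethoxy-4-(pivaloyloxy)phenyl]-7-methoxy-2,3-dihydro-1-benzofuran-5-yl]prop-2-enoic acid, via arylidenemalonic acid 11 (not isolated)
Conditions: malonic acid (3 equiv), pyridine, piperidine (10 mol %), 85 °C
Reagents that add atoms: malonic acid, OC(=O)CC(O)=O
Why: Knoevenagel condensation of the aryl aldehyde with malonic acid and pyridine-promoted decarboxylation of the arylidenemalonic acid (Doebner modification) should give the E-acrylic acid, as in the classical preparation of ferulic acid from vanillin-type aldehydes; no stereocentre is touched, and partial loss of a protecting group would be harmless because both are removed next.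

Step 9
Reactants: 12 (E)-3-[(2S,3R)-3-{[(tert-butyldimethylsilyl)oxy]methyl}-2-[3,5-dimethoxy-4-(pivaloyloxy)phenyl]-7-methoxy-2,3-dihydro-1-benzofuran-5-yl]prop-2-enoic acid
Product: 14 (E)-3-[(2S,3R)-2-(4-hydroxy-3,5-dimethoxyphenyl)-3-(hydroxymethyl)-7-methoxy-2,3-dihydro-1-benzofuran-5-yl]prop-2-enoic acid (CNP0224723.1), via O-pivaloyl hydroxymethyl acid 13 (not isolated)
Conditions: 2 M HCl, THF, rt; then LiOH (excess), H2O, 40 °C; HCl to pH 2
Reagents that add atoms: none
Why: Acid-catalysed hydrolysis of the primary silyl ether while the electron-poor pivalate still protects the benzylic C2–O bond against ionisation, then saponification of the hindered aryl pivalate by hydroxide at a temperature where the phenoxide should not open the dihydrofuran ring; both are standard protecting-group removals.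

**Compound list**
1 | 4-bromo-2,6-dimethoxyphenol | COc1cc(Br)cc(OC)c1O | starting material
2 | 4-bromo-2,6-dimethoxyphenyl pivalate | COc1cc(Br)cc(OC)c1OC(=O)C(C)(C)C | intermediate
3 | tert-butyldimethyl(prop-2-yn-1-yloxy)silane | C#CCO[Si](C)(C)C(C)(C)C | starting material
4 | 4-[3-(tert-butyldimethylsilyloxy)prop-1-yn-1-yl]-2,6-dimethoxyphenyl pivalate | COc1cc(C#CCO[Si](C)(C)C(C)(C)C)cc(OC)c1OC(=O)C(C)(C)C | intermediate
5 | 4-[(Z)-3-(tert-butyldimethylsilyloxy)prop-1-en-1-yl]-2,6-dimethoxyphenyl pivalate | COc1cc(/C=C\CO[Si](C)(C)C(C)(C)C)cc(OC)c1OC(=O)C(C)(C)C | intermediate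
6 | 4-[(2R,3S)-3-{[(tert-butyldimethylsilyl)oxy]methyl}oxiran-2-yl]-2,6-dimethoxyphenyl pivalate (cis) | COc1cc([C@H]2O[C@H]2CO[Si](C)(C)C(C)(C)C)cc(OC)c1OC(=O)C(C)(C)C | intermediate
7 | methyl 4-iodo-3-methoxybenzoate | COC(=O)c1ccc(I)c(OC)c1 | starting material
8 | (4-iodo-3-methoxyphenyl)methanol | OCc1ccc(I)c(OC)c1 | intermediate
9 | 4-iodo-3-methoxybenzaldehyde | O=Cc1ccc(I)c(OC)c1 | intermediate
10 | 4-[(2S,3R)-3-{[(tert-butyldimethylsilyl)oxy]methyl}-5-formyl-7-methoxy-2,3-dihydro-1-benzofuran-2-yl]-2,6-dimethoxyphenyl pivalate (trans) | COc1cc([C@H]2Oc3c(OC)cc(C=O)cc3[C@@H]2CO[Si](C)(C)C(C)(C)C)cc(OC)c1OC(=O)C(C)(C)C | intermediate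
11 | 2-{[(2S,3R)-3-{[(tert-butyldimethylsilyl)oxy]methyl}-2-[3,5-dimethoxy-4-(pivaloyloxy)phenyl]-7-methoxy-2,3-dihydro-1-benzofuran-5-yl]methylidene}propanedioic acid | COc1cc([C@H]2Oc3c(OC)cc(C=C(C(=O)O)C(=O)O)cc3[C@@H]2CO[Si](C)(C)C(C)(C)C)cc(OC)c1OC(=O)C(C)(C)C | intermediate
12 | (E)-3-[(2S,3R)-3-{[(tert-butyldimethylsilyl)oxy]methyl}-2-[3,5-dimethoxy-4-(pivaloyloxy)phenyl]-7-methoxy-2,3-dihydro-1-benzofuran-5-yl]prop-2-enoic acid | COc1cc([C@H]2Oc3c(OC)cc(/C=C/C(=O)O)cc3[C@@H]2CO[Si](C)(C)C(C)(C)C)cc(OC)c1OC(=O)C(C)(C)C | intermediate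
13 | (E)-3-[(2S,3R)-2-[3,5-dimethoxy-4-(pivaloyloxy)phenyl]-3-(hydroxymethyl)-7-methoxy-2,3-dihydro-1-benzofuran-5-yl]prop-2-enoic acid | COc1cc([C@H]2Oc3c(OC)cc(/C=C/C(=O)O)cc3[C@@H]2CO)cc(OC)c1OC(=O)C(C)(C)C | intermediate
14 | (E)-3-[(2S,3R)-2-(4-hydroxy-3,5-dimethoxyphenyl)-3-(hydroxymethyl)-7-methoxy-2,3-dihydro-1-benzofuran-5-yl]prop-2-enoic acid | COc1cc([C@H]2Oc3c(OC)cc(/C=C/C(=O)O)cc3[C@@H]2CO)cc(OC)c1O | target

**Step count and risks**
Total: 9 steps. Longest linear sequence: 7 steps (steps 1–4 and 7–9); steps 5 and 6 prepare the second fragment.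

Step 7 (the new method) is the most likely to fail.
- What may go wrong: the oxirane may open at benzylic C2 instead of C3. The epoxide may ionise or be epimerised by iodide before the C–C bond forms, which would erode the trans relationship and the optical purity. It may isomerise to a ketone, the palladium alkoxide may undergo β-hydride elimination, or the hindered internal epoxide may not react with the palladacycle at all.
- Fallback (known chemistry): it sets out from aryl bromide 2 and comes back at 10. Suzuki–Miyaura coupling of 2 with purchased (E)-tert-butyldimethyl{[3-(4,4,5,5-tetramethyl-1,3,2-dioxaborolan-2-yl)prop-2-en-1-yl]oxy}silane (PdCl2(dppf), K3PO4, dioxane/H2O, 80 °C) should give the E-alkene silyl ether F1. Palladium-catalysed oxyarylation of F1 with purchased 4-hydroxy-3-iodo-5-methoxybenzaldehyde (Pd(OAc)2, Ag2CO3, acetone, reflux) is the known annulation of ortho-iodophenols with 1-arylpropenes. Syn carbopalladation puts the aryl carbon on the non-benzylic alkene carbon and the phenol oxygen then bonds to the benzylic one, so the benzylic bias that endangers step 7 here sets the regiochemistry. This should give the racemic trans-dihydrobenzofuran aldehyde F2. Preparative chromatography on a chiral stationary phase (amylose tris(3,5-dimethylphenylcarbamate)) would separate the enantiomers; the (2S,3R) enantiomer is 10 and the route continues with step 8.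

Step 4 is the second risk.
- What may go wrong: stepwise collapse of the radical intermediate of the manganese-oxo transfer with C–C bond rotation, which leaks cis-alkene into trans-epoxide, and incomplete facial discrimination, which lowers the optical purity.
- Fallback: it sets out from Z-alkene 5 and comes back at 6. Desilylation (HF·pyridine, THF, 0 °C) should give the Z-allylic alcohol F3. Sharpless asymmetric epoxidation (Ti(OiPr)4, L-(+)-diisopropyl tartrate, tBuOOH, 4 Å molecular sieves, CH2Cl2, −20 °C) transfers oxygen in a concerted way, so no trans-epoxide can arise, and with the L-(+)-tartrate should give the (2R,3S)-cis-epoxy alcohol F4. Silylation (TBSCl, imidazole, CH2Cl2) returns 6.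

Step 3 is the third risk.
- What may go wrong: over-reduction to the saturated chain and Z-to-E isomerisation on the palladium surface.
- Fallback: it sets out from alkyne 3 and aryl bromide 2 and comes back at 5; the Z geometry is fixed in a boron reagent before the aryl group is attached. Rhodium-catalysed trans-hydroboration of 3 with pinacolborane ([Rh(cod)Cl]2, P(iPr)3, Et3N, cyclohexane, rt) should give the Z-alkenylboronate F5. Suzuki–Miyaura coupling of F5 with 2 (Pd(PPh3)4, K3PO4, dioxane/H2O, 70 °C) proceeds with retention of alkene geometry and gives 5.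

**Further compounds**
F1 | step 7 | 4-[(E)-3-(tert-butyldimethylsilyloxy)prop-1-en-1-yl]-2,6-dimethoxyphenyl pivalate | COc1cc(/C=C/CO[Si](C)(C)C(C)(C)C)cc(OC)c1OC(=O)C(C)(C)C
F2 | step 7 | racemic trans-4-[3-{[(tert-butyldimethylsilyl)oxy]methyl}-5-formyl-7-methoxy-2,3-dihydro-1-benzofuran-2-yl]-2,6-dimethoxyphenyl pivalate (1:1 mixture of the (2S,3R) and (2R,3S) enantiomers) | COc1cc([C@H]2Oc3c(OC)cc(C=O)cc3[C@@H]2CO[Si](C)(C)C(C)(C)C)cc(OC)c1OC(=O)C(C)(C)C.COc1cc([C@@H]2Oc3c(OC)cc(C=O)cc3[C@H]2CO[Si](C)(C)C(C)(C)C)cc(OC)c1OC(=O)C(C)(C)C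
F3 | step 4 | 4-[(Z)-3-hydroxyprop-1-en-1-yl]-2,6-dimethoxyphenyl pivalate | COc1cc(/C=C\CO)cc(OC)c1OC(=O)C(C)(C)C
F4 | step 4 | 4-[(2R,3S)-3-(hydroxymethyl)oxiran-2-yl]-2,6-dimethoxyphenyl pivalate (cis) | COc1cc([C@H]2O[C@H]2CO)cc(OC)c1OC(=O)C(C)(C)C
F5 | step 3 | (Z)-tert-butyldimethyl{[3-(4,4,5,5-tetramethyl-1,3,2-dioxaborolan-2-yl)prop-2-en-1-yl]oxy}silane | CC(C)(C)[Si](C)(C)OC/C=C\B1OC(C)(C)C(C)(C)O1
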